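The cyclopentanone ring (C8–C12) is read as a three-carbon enoate unit, C9–C8–C12, joined to a two-carbon unit, C10–C11; its β-hydroxy ketone C9(=O)–C10–C11(OH) is the hydrate of a C10=C11 enone. A nickel-catalysed reductive [3+2] cycloaddition of an acyclic phenyl (E)-enoate, which already carries the whole C13–C20 chain, with trimethylsilylacetylene forms C11–C12 and C9–C10 in one operation, and a chiral carbene ligand sets C12. From this single ring stereocenter C8 (enolate alkylation with the C1–C7 chain) and C11 (conjugate borylation, then oxidation) are relayed by substrate control; C15 and C19 are bought as epoxides.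

Key step: step 6

Remark: atoms are numbered as in prostanoic acid (C1 carboxyl carbon, ring C8–C12, C20 methyl); the sense of induction of the carbene ligand in step 6 is assumed to be assignable on a model enoate, and the antipode that gives (R) at C12 is used.

Step 1
Reactants: 1 (R)-epichlorohydrin; 2 allylmagnesium chloride
Product: 4 (R)-2-(but-3-en-1-yl)oxirane, via chlorohydrin 3 (not isolated)
Conditions: CuI (5 mol %), THF, −40 °C; then NaOH (50 % aq), rt
Reagents that add atoms: none
Why: Copper-catalysed Grignard opening of the epoxide at its CH2 terminus and Williamson-type closure of the chlorohydrin relay the epoxide along the chain; no bond at the stereocenter is touched, so the bought center becomes C15.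

Step 2
Reactants: 5 methyl phenyl sulfone; 4 (R)-2-(but-3-en-1-yl)oxirane; 6 (R)-propylene oxide
Product: 8 (2R,6R)-4-(phenylsulfonyl)dec-9-ene-2,6-diol (mixture at C4), via hydroxy sulfone 7 (not isolated)
Conditions: 5, n-BuLi (1.0 equiv), THF, −78 °C; 4, DMPU, −78 °C → rt; n-BuLi (1.1 equiv), −78 °C; 6, −78 °C → rt; aq NH4Cl
Reagents that add atoms: none
Why: Sulfone-linchpin coupling: the α-sulfonyl carbanion and then the dianion of hydroxy sulfone 7 open the two terminal epoxides at their CH2 carbons (SN2), so C15 and C19 are taken over unchanged, while the sulfonyl-bearing C17 (a mixture) is erased in step 4.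

Step 3
Reactants: 8 (2R,6R)-4-(phenylsulfonyl)dec-9-ene-2,6-diol
Product: 9 (2R,6R)-2,6-bis(tert-butyldimethylsilyloxy)-4-(phenylsulfonyl)dec-9-ene (mixture at C4)
Conditions: TBSCl, imidazole, DMF, rt
Reagents that add atoms: tert-butyldimethylsilyl chloride, CC(C)(C)[Si](C)(C)Cl
Why: Standard imidazole-assisted silylation of the two secondary alcohols, which masks them for steps 4 to 12.

Step 4
Reactants: 9 (2R,6R)-2,6-bis(tert-butyldimethylsilyloxy)-4-(phenylsulfonyl)dec-9-ene
Product: 10 (5S,9R)-5,9-bis(tert-butyldimethylsilyloxy)dec-1-ene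
Conditions: 6 % Na(Hg), Na2HPO4, MeOH/THF, −20 °C
Reagents that add atoms: none
Why: Reductive desulfonylation by electron transfer from Na(Hg); the sulfone has no β-leaving group and the terminal alkene and silyl ethers are inert.

Step 5
Reactants: 10 (5S,9R)-5,9-bis(tert-butyldimethylsilyloxy)dec-1-ene; 11 phenyl acrylate
Product: 12 phenyl (2E,6S,10R)-6,10-bis(tert-butyldimethylsilyloxy)undec-2-enoate
Conditions: second-generation Hoveyda–Grubbs catalyst (3 mol %), 11 (3 equiv), CH2Cl2, 40 °C
Reagents that add atoms: none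
Why: Olefin cross-metathesis of a terminal alkene with an acrylate, which should be E-selective and gives the aryl enoate needed for step 6.

Step 6
Reactants: 12 phenyl (2E,6S,10R)-6,10-bis(tert-butyldimethylsilyloxy)undec-2-enoate; 13 ethynyltrimethylsilane
Product: 14 (4R)-4-[(3S,7R)-3,7-bis(tert-butyldimethylsilyloxy)octyl]-2-(trimethylsilyl)cyclopent-2-en-1-one
Conditions: Ni(cod)2 (10 mol %), bulky C1-symmetric chiral NHC·HBF4 (12 mol %), KOtBu (12 mol %), Et3B (3 equiv), MeOH/THF 1:8, 50 °C, 13 (2 equiv) added over 6 h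
Reagents that add atoms: none
Why: Zerovalent nickel bearing the carbene ligand binds the s-cis enoate and the alkyne and closes by oxidative cyclisation to a seven-membered oxygen-bound nickel enolate, which forms C11–C12; methanol protonates the enolate at C8, the alkenylnickel carbon C10 then adds to the ester carbonyl C9 and phenoxide leaves, which forms C9–C10, and Et3B returns divalent nickel to zerovalent nickel. The closest known reaction type is the nickel-catalysed reductive [3+2] cycloaddition of aryl enoates with alkynes, which has an enantioselective version with bulky chiral carbene ligands. The five-membered ring closes in the second bond formation by a 5-exo-trig addition of the alkenylnickel to the ester carbonyl followed by elimination (an intramolecular acyl substitution). The only new stereocenter, C12, is set in the oxidative cyclisation by the ligand (catalyst control, since C15 and C19 are too far away to interfere). The step needs regioselective alkyne insertion (C–C bond at the unsubstituted alkyne carbon, silicon next to nickel), which the steric demand of SiMe3 and the α-silyl stabilisation of the C–Ni bond should secure, and ring closure in preference to simple reductive coupling, which the good phenoxide leaving group should secure; slow addition of the alkyne should suppress its oligomerisation.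

Step 7
Reactants: 15 hex-5-ynoic acid
Product: 16 7-hydroxyhept-5-ynoic acid
Conditions: n-BuLi (2.2 equiv), THF, −78 → 0 °C; (CH2O)n, rt; aq HCl
Reagents that add atoms: paraformaldehyde (formaldehyde), C=O
Why: Addition of the acetylide of the carboxylate–acetylide dianion to formaldehyde (alkyne hydroxymethylation).

Step 8
Reactants: 16 7-hydroxyhept-5-ynoic acid
Product: 17 methyl 7-hydroxyhept-5-ynoate
Conditions: MeOH, H2SO4 (cat.), rt
Reagents that add atoms: methanol, CO
Why: Fischer esterification; the propargylic alcohol does not interfere.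

Step 9
Reactants: 17 methyl 7-hydroxyhept-5-ynoate
Product: 18 methyl (5Z)-7-hydroxyhept-5-enoate
Conditions: H2 (1 atm), Pd/CaCO3 poisoned with Pb(OAc)2, quinoline, EtOAc, rt
Reagents that add atoms: none
Why: Lindlar semihydrogenation: syn delivery of hydrogen on poisoned palladium gives the (Z)-alkene that becomes C5=C6.

Step 10
Reactants: 18 methyl (5Z)-7-hydroxyhept-5-enoate
Product: 19 methyl (5Z)-7-iodohept-5-enoate
Conditions: I2, PPh3, imidazole, CH2Cl2, 0 °C, dark
Reagents that add atoms: iodine, II
Why: Appel-type iodination (iodophosphonium activation, then SN2 displacement at the primary allylic carbon), which keeps the Z geometry.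

Step 11
Reactants: 14 (4R)-4-[(3S,7R)-3,7-bis(tert-butyldimethylsilyloxy)octyl]-2-(trimethylsilyl)cyclopent-2-en-1-one; 19 methyl (5Z)-7-iodohept-5-enoate
Product: 20 methyl (5Z)-7-[(1R,5R)-5-[(3S,7R)-3,7-bis(tert-butyldimethylsilyloxy)octyl]-2-oxo-3-(trimethylsilyl)cyclopent-3-en-1-yl]hept-5-enoate
Conditions: LDA, THF, −78 °C; 19, DMPU, −78 → −40 °C
Reagents that add atoms: none
Why: Kinetic deprotonation at C8 gives the cross-conjugated lithium dienolate, and SN2 alkylation by the allylic iodide on the face opposite to the adjacent C12 side chain sets C8 trans to C12 by substrate control (enolate alkylation).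

Step 12
Reactants: 20 methyl (5Z)-7-[(1R,5R)-5-[(3S,7R)-3,7-bis(tert-butyldimethylsilyloxy)octyl]-2-oxo-3-(trimethylsilyl)cyclopent-3-en-1-yl]hept-5-enoate
Product: 23 methyl (5Z)-7-[(1R,2R,3R)-2-[(3S,7R)-3,7-bis(tert-butyldimethylsilyloxy)octyl]-3-hydroxy-5-oxocyclopentyl]hept-5-enoate, via silyl boryl ketone 21 (not isolated), via boryl ketone 22 (not isolated)
Conditions: CuCl (10 mol %), NaOtBu (15 mol %), Xantphos (10 mol %), B2pin2 (1.2 equiv), MeOH (2 equiv), THF, rt; then K2CO3, MeOH, 0 °C; then 30 % H2O2, pH 7 phosphate buffer, THF, 0 °C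
Reagents that add atoms: hydrogen peroxide, OO
Why: Copper-catalysed conjugate borylation should place boron on C11 on the face opposite to the adjacent C12 side chain (substrate control), methanolysis cleaves the labile α-silyl ketone at C10 while C8 stays in its thermodynamically favoured trans arrangement, and stereoretentive oxidation of the C–B bond gives the 11-hydroxyl at neutral pH.

Step 13
Reactants: 23 methyl (5Z)-7-[(1R,2R,3R)-2-[(3S,7R)-3,7-bis(tert-butyldimethylsilyloxy)octyl]-3-hydroxy-5-oxocyclopentyl]hept-5-enoate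
Product: 24 methyl (5Z)-7-[(1R,2R,3R)-3-hydroxy-2-[(3S,7R)-3,7-dihydroxyoctyl]-5-oxocyclopentyl]hept-5-enoate
Conditions: HF·pyridine, MeCN, 0 °C
Reagents that add atoms: none
Why: Fluoride-mediated cleavage of both silyl ethers under mildly acidic conditions that the β-hydroxy ketone should tolerate.

Step 14
Reactants: 24 methyl (5Z)-7-[(1R,2R,3R)-3-hydroxy-2-[(3S,7R)-3,7-dihydroxyoctyl]-5-oxocyclopentyl]hept-5-enoate
Product: 25 (5Z)-7-[(1R,2R,3R)-3-hydroxy-2-[(3S,7R)-3,7-dihydroxyoctyl]-5-oxocyclopentyl]hept-5-enoic acid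
Conditions: porcine liver esterase, pH 7.4 phosphate buffer/acetone, 30 °C
Reagents that add atoms: water, O
Why: Enzymatic ester hydrolysis at neutral pH, which avoids base-induced loss of water from the β-hydroxy ketone and epimerisation at C8.

Compound list
1 | (R)-epichlorohydrin [(R)-2-(chloromethyl)oxirane] | ClC[C@H]1CO1 | starting material
2 | allylmagnesium chloride | C=CC[Mg]Cl | starting material
3 | (R)-1-chlorohex-5-en-2-ol (magnesium alkoxide in the flask) | ClC[C@H](O)CCC=C | intermediate
4 | (R)-2-(but-3-en-1-yl)oxirane | C=CCC[C@@H]1CO1 | intermediate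
5 | methyl phenyl sulfone | CS(=O)(=O)c1ccccc1 | starting material
6 | (R)-propylene oxide [(R)-2-methyloxirane] | C[C@@H]1CO1 | starting material
7 | (R)-1-(phenylsulfonyl)hept-6-en-3-ol (lithium alkoxide in the flask) | O=S(=O)(CC[C@H](O)CCC=C)c1ccccc1 | intermediate
8 | (2R,6R)-4-(phenylsulfonyl)dec-9-ene-2,6-diol (mixture at C4) | C[C@@H](O)CC(S(=O)(=O)c1ccccc1)C[C@H](O)CCC=C | intermediate
9 | (2R,6R)-2,6-bis(tert-butyldimethylsilyloxy)-4-(phenylsulfonyl)dec-9-ene (mixture at C4) | C[C@@H](O[Si](C)(C)C(C)(C)C)CC(S(=O)(=O)c1ccccc1)C[C@H](O[Si](C)(C)C(C)(C)C)CCC=C | intermediate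
10 | (5S,9R)-5,9-bis(tert-butyldimethylsilyloxy)dec-1-ene | C[C@@H](O[Si](C)(C)C(C)(C)C)CCC[C@H](O[Si](C)(C)C(C)(C)C)CCC=C | intermediate
11 | phenyl acrylate | C=CC(=O)Oc1ccccc1 | starting material
12 | phenyl (2E,6S,10R)-6,10-bis(tert-butyldimethylsilyloxy)undec-2-enoate | C[C@@H](O[Si](C)(C)C(C)(C)C)CCC[C@H](O[Si](C)(C)C(C)(C)C)CC/C=C/C(=O)Oc1ccccc1 | intermediate
13 | ethynyltrimethylsilane | C#C[Si](C)(C)C | starting material
14 | (4R)-4-[(3S,7R)-3,7-bis(tert-butyldimethylsilyloxy)octyl]-2-(trimethylsilyl)cyclopent-2-en-1-one | C[C@@H](O[Si](C)(C)C(C)(C)C)CCC[C@H](O[Si](C)(C)C(C)(C)C)CC[C@H]1C=C([Si](C)(C)C)C(=O)C1 | intermediate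
15 | hex-5-ynoic acid | OC(=O)CCCC#C | starting material
16 | 7-hydroxyhept-5-ynoic acid | OC(=O)CCCC#CCO | intermediate
17 | methyl 7-hydroxyhept-5-ynoate | COC(=O)CCCC#CCO | intermediate
18 | methyl (5Z)-7-hydroxyhept-5-enoate | COC(=O)CCC/C=C\CO | intermediate
19 | methyl (5Z)-7-iodohept-5-enoate | COC(=O)CCC/C=C\CI | intermediate
20 | methyl (5Z)-7-[(1R,5R)-5-[(3S,7R)-3,7-bis(tert-butyldimethylsilyloxy)octyl]-2-oxo-3-(trimethylsilyl)cyclopent-3-en-1-yl]hept-5-enoate | C[C@@H](O[Si](C)(C)C(C)(C)C)CCC[C@H](O[Si](C)(C)C(C)(C)C)CC[C@H]1C=C([Si](C)(C)C)C(=O)[C@@H]1C/C=C\CCCC(=O)OC | intermediate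
21 | silyl boryl ketone: ketone 23 with a pinacolboryl group in place of the C11 hydroxyl (same spatial position, trans to the C12 chain) and a trimethylsilyl group on C10 (both C10 epimers) | C[C@@H](O[Si](C)(C)C(C)(C)C)CCC[C@H](O[Si](C)(C)C(C)(C)C)CC[C@H]1[C@H](B2OC(C)(C)C(C)(C)O2)C([Si](C)(C)C)C(=O)[C@@H]1C/C=C\CCCC(=O)OC | intermediate
22 | methyl (5Z)-7-[(1R,2S,3R)-2-[(3S,7R)-3,7-bis(tert-butyldimethylsilyloxy)octyl]-5-oxo-3-(4,4,5,5-tetramethyl-1,3,2-dioxaborolan-2-yl)cyclopentyl]hept-5-enoate | C[C@@H](O[Si](C)(C)C(C)(C)C)CCC[C@H](O[Si](C)(C)C(C)(C)C)CC[C@H]1[C@H](B2OC(C)(C)C(C)(C)O2)CC(=O)[C@@H]1C/C=C\CCCC(=O)OC | intermediate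
23 | methyl (5Z)-7-[(1R,2R,3R)-2-[(3S,7R)-3,7-bis(tert-butyldimethylsilyloxy)octyl]-3-hydroxy-5-oxocyclopentyl]hept-5-enoate | C[C@@H](O[Si](C)(C)C(C)(C)C)CCC[C@H](O[Si](C)(C)C(C)(C)C)CC[C@H]1[C@H](O)CC(=O)[C@@H]1C/C=C\CCCC(=O)OC | intermediate
24 | methyl (5Z)-7-[(1R,2R,3R)-3-hydroxy-2-[(3S,7R)-3,7-dihydroxyoctyl]-5-oxocyclopentyl]hept-5-enoate | C[C@@H](O)CCC[C@H](O)CC[C@H]1[C@H](O)CC(=O)[C@@H]1C/C=C\CCCC(=O)OC | intermediate
25 | (5Z)-7-[(1R,2R,3R)-3-hydroxy-2-[(3S,7R)-3,7-dihydroxyoctyl]-5-oxocyclopentyl]hept-5-enoic acid [(5Z,8R,11R,12R,15S,19R)-11,15,19-trihydroxy-9-oxoprost-5-enoic acid] | C[C@@H](O)CCC[C@H](O)CC[C@H]1[C@H](O)CC(=O)[C@@H]1C/C=C\CCCC(=O)O | target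

Total step count: 14. Longest linear sequence: 10 steps (steps 1–6 and 11–14).

Steps most likely to fail

1. Step 6. The terminal silylalkyne may oligomerise at zerovalent nickel faster than it enters the cycloaddition, the alkenylnickel may be protonated before it closes the ring, or the ligand may discriminate the enoate faces poorly. In that case the ring would be built bond by bond from 12. A rhodium-catalysed asymmetric conjugate addition of the Hayashi–Miyaura type (Rh(acac)(C2H4)2, the BINAP antipode that gives (R), potassium vinyltrifluoroborate, dioxane/water) should give phenyl (3R,6S,10R)-6,10-bis(tert-butyldimethylsilyloxy)-3-ethenylundecanoate F1. Aminolysis with MeNHOMe·HCl and i-PrMgCl should give the N-methoxy-N-methylamide F2, and vinylmagnesium bromide the dienone F3. Ring-closing metathesis with second-generation Grubbs catalyst should then give the silicon-free (4R)-4-alkylcyclopent-2-en-1-one F4. Alkylation of F4 with 19 under the conditions of step 11 should give the trans-disubstituted cyclopentenone F5. Its copper-catalysed conjugate borylation (step 12 without the desilylation stage) comes back to the route at 22.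

2. Step 12. At the oxidation stage the C11 oxygen may be lost again across C10–C11 (Peterson-type loss of silanol if silicon is still on C10, or β-elimination to the enone), or boron may add with poor facial selectivity. The oxygen would then be brought in as an epoxide, starting from 20. Weitz–Scheffer epoxidation (H2O2, NaOH, MeOH, −20 °C) on the face opposite to the C12 chain should give the silyl epoxy ketone F6. KF in MeOH should remove the silyl group to give the 10,11-epoxy ketone F7. Reductive opening of the C10–O bond with sodium phenylseleno(triethoxy)borate (from (PhSe)2 and NaBH4, with AcOH in EtOH, 0 °C) then comes back to the route at 23.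

3. Step 11. The enolate may be alkylated twice, may equilibrate by proton transfer (including deprotonation at C12, with loss of the ring stereocenter), or the allylic iodide may react in the SN2′ sense. A linear, more reactive propargylic electrophile would then be used. Methyl 7-iodohept-5-ynoate F8 would be made from 17 (I2, PPh3, imidazole). The lithium enolate of 14, transmetalated with Me2Zn, would be alkylated with it to give the alkynyl enone F9. Lindlar semihydrogenation (H2, Pd/CaCO3 poisoned with Pb(OAc)2, quinoline) then comes back to the route at 20.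

Further compounds
F1 | step 6 | phenyl (3R,6S,10R)-6,10-bis(tert-butyldimethylsilyloxy)-3-ethenylundecanoate | C[C@@H](O[Si](C)(C)C(C)(C)C)CCC[C@H](O[Si](C)(C)C(C)(C)C)CC[C@H](CC(=O)Oc1ccccc1)C=C
F2 | step 6 | (3R,6S,10R)-6,10-bis(tert-butyldimethylsilyloxy)-3-ethenyl-N-methoxy-N-methylundecanamide | C[C@@H](O[Si](C)(C)C(C)(C)C)CCC[C@H](O[Si](C)(C)C(C)(C)C)CC[C@H](CC(=O)N(C)OC)C=C
F3 | step 6 | (5R,8S,12R)-8,12-bis(tert-butyldimethylsilyloxy)-5-ethenyltridec-1-en-3-one | C[C@@H](O[Si](C)(C)C(C)(C)C)CCC[C@H](O[Si](C)(C)C(C)(C)C)CC[C@H](CC(=O)C=C)C=C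
F4 | step 6 | (4R)-4-[(3S,7R)-3,7-bis(tert-butyldimethylsilyloxy)octyl]cyclopent-2-en-1-one | C[C@@H](O[Si](C)(C)C(C)(C)C)CCC[C@H](O[Si](C)(C)C(C)(C)C)CC[C@H]1C=CC(=O)C1
F5 | step 6 | methyl (5Z)-7-[(1R,5S)-5-[(3S,7R)-3,7-bis(tert-butyldimethylsilyloxy)octyl]-2-oxocyclopent-3-en-1-yl]hept-5-enoate | C[C@@H](O[Si](C)(C)C(C)(C)C)CCC[C@H](O[Si](C)(C)C(C)(C)C)CC[C@H]1C=CC(=O)[C@@H]1C/C=C\CCCC(=O)OC
F6 | step 12 | 10,11-epoxide of 20 on the face opposite to the C12 chain, trimethylsilyl group still on C10 | C[C@@H](O[Si](C)(C)C(C)(C)C)CCC[C@H](O[Si](C)(C)C(C)(C)C)CC[C@H]1[C@@H]2O[C@]2([Si](C)(C)C)C(=O)[C@@H]1C/C=C\CCCC(=O)OC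
F7 | step 12 | silicon-free 10,11-epoxy ketone (epoxide on the face opposite to the C12 chain) | C[C@@H](O[Si](C)(C)C(C)(C)C)CCC[C@H](O[Si](C)(C)C(C)(C)C)CC[C@H]1[C@@H]2O[C@@H]2C(=O)[C@@H]1C/C=C\CCCC(=O)OC
F8 | step 11 | methyl 7-iodohept-5-ynoate | COC(=O)CCCC#CCI
F9 | step 11 | methyl 7-[(1R,5R)-5-[(3S,7R)-3,7-bis(tert-butyldimethylsilyloxy)octyl]-2-oxo-3-(trimethylsilyl)cyclopent-3-en-1-yl]hept-5-ynoate | C[C@@H](O[Si](C)(C)C(C)(C)C)CCC[C@H](O[Si](C)(C)C(C)(C)C)CC[C@H]1C=C([Si](C)(C)C)C(=O)[C@@H]1CC#CCCCC(=O)OC
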